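Remarks on conventions and assumptions (chemistry only):
- Numbering follows the target: ring B = C1–C5 and C10 (C3 carbinol/ketone carbon, C4 methyl-bearing); ring A = C5–C10 (C7 carbonyl in the key-step product, C8 and C9 methyl-bearing); C11 = oxymethylene carbon on C9. β is the face of the C5 methyl, α the face of H10.
- Compounds 5–8 are racemic; for 6–8 the SMILES shows the enantiomer that is carried on.
- Consistency check: the (S)-oxirane and (E)-enol ether of 18 map onto the 8α,9β-dimethyl array of 20 and 30 (inversion at C9, chair closure), so these structures need no correction. The C3 silyl ether configuration is a spectator; 3α (equatorial) is kept.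
- Assumption: the lipase in step 5 acylates the (R)-carbinol, as the empirical size rule predicts. If the sense were reversed, the recovered alcohol would be carried through steps 6–7 instead.

## Structural features

The target is a trans-fused decalin in which C9 carries a methyl group and the oxymethylene C11, joined through an aryl ether oxygen to C7 of a coumarin (the umbelliferone unit). Five stereocentres are contiguous along C4–C5–C10–C9–C8: C4 (β-methyl, equatorial, next to the C3 ketone), C5 (quaternary, β-methyl axial), C10 (α-H), C9 (quaternary, β-methyl axial, α-CH2OAr equatorial) and C8 (α-methyl axial). The C5 and C9 methyl groups are 1,3-diaxial and the C8 and C9 methyl groups are trans-diaxial, so C8 has the configuration that neither equilibration nor axial protonation of a C7 enolate would deliver. Fragile points are the coumarin lactone and its conjugated alkene (strong base, hydride, hydrogenation) and, in intermediates, a C8 centre beside a C7 carbonyl. The C4 centre beside the C3 ketone is epimerisable, but its equatorial configuration is the stable one. The real difficulty is the vicinal pair C8/C9, one of them quaternary, built next to the quaternary C5, together with an ether bond at the neopentyl C11. The key step uses the fact that the C9 substituents (methyl plus oxymethylene) are exactly what a 2,2-disubstituted oxirane on C9/C11 leaves behind when it is opened at its fully substituted carbon. With C8 of a C7 silyl enol ether as the nucleophile, the ring-A bond C8–C9, the C11 oxygen and a removable C7 carbonyl appear together.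

## Logic of the disconnections

**30 ⇒ 28 (via 29).** No skeletal bond is cut; the C3 carbonyl is carried as a silyl-protected equatorial carbinol. A free C3 ketone would compete as an electrophile in the Lewis-acid step and in the organometallic steps, and the carbinol is also the handle for resolution. The forward steps (desilylation, oxidation) must spare the coumarin. C4 is safe because its configuration is the thermodynamic one.

**28 ⇒ 26 + 27.** The O–C11 aryl ether bond is cut so that the base- and reduction-sensitive coumarin arrives last and convergently. This demands substitution at a neopentyl carbon, hence a triflate leaving group. C9 has no hydrogen, so elimination cannot compete.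

**26 ⇒ 25 ⇒ 24 ⇒ 23 ⇒ 21 ⇒ 20.** A carbonyl is put back on C7, where the enol ether nucleophile leaves it. The forward removal must not enolise toward C8 and must not depend on nucleophilic attack at the shielded C7 carbon. It therefore runs through the C6-side enol triflate, palladium/formate reduction and hydrogenation. The C11 hydroxyl is masked as an allyl carbonate that the same palladium step removes.

**20 ⇒ 18 (key).** The C8–C9 bond is cut, opening ring A. A bicyclic compound with two new stereocentres becomes a ring-B cyclohexane with two equatorial side chains; C9 is encoded in the oxirane configuration and C8 in the enol ether geometry. The forward step needs the (E)-enol ether, the correct oxirane epimer, and C–C bond formation with inversion before the oxirane ionises.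

**18 ⇒ 16 ⇒ 14.** The O–Si bond of the enol ether and then the C7=O bond (as C7=CH2) are cut. The C7 ketone is kept masked as a 1,1-disubstituted alkene until after the oxirane is in place, so the sulfur ylide never faces two ketones. One ozonolysis replaces a three-step allyl-to-ethyl-ketone sequence. Demands: ozonolysis that spares the oxirane, then regioselective and (E)-selective enolisation at C8.

**14 ⇒ 12 + 13.** The C9–C11 and C11–O bonds of the oxirane are cut (methylene transfer to the C9 acetyl group). The forward addition must choose the correct face of the ketone under control of C10 and the quaternary C5.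

**12 ⇒ 11 ⇒ 9.** The O–Si bond and the C9–CH3 bond are cut, returning the acetyl group to the ester of the resolved acetate. One organolithium step is asked to convert the hindered ester into the methyl ketone and remove the acetate, without epimerising C10.

**9 ⇒ 8 ⇒ 7.** No skeletal bond is cut. The acetate comes from kinetic resolution of the racemic equatorial alcohol, and the alcohol from the ketone. The reduction must be thermodynamically controlled, because hydride would approach away from the axial C5 methyl and give the axial epimer. The enzyme must distinguish the enantiomers of a hindered carbinol.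

**7 ⇒ 5 + 3.** The C5–C6 bond is cut (conjugate allylation), which removes the quaternary C5. The forward step must add to a tetrasubstituted enone trans to the ester; C4 then settles by protonation and equilibration.

**5 ⇒ 4 and 3 ⇒ 1 + 2.** The C4–CH3 bond (enolate methylation) and the vinyl–CH2Si bond (cross-coupling) are cut, reaching commercial materials.

## Other disconnections considered

**Alternative 1:** Ring B is cut at C10–C1 and C5–C4, leaving the ring-A enone A1 with the C9 quaternary centre and protected C11 oxygen already present. Forward, copper-catalysed addition of a vinyl Grignard reagent to C10, then alkylation of the enolate at C5 with a silyl-capped propargyl bromide, would give A2.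
- In favour: two C–C bonds and two stereocentres (C10, C5) in one flask by a well-established conjugate addition/enolate trapping sequence with its usual trans outcome.
- Better than the chosen plan: C11 is protected from the start, so there is no oxirane and no unmasking of C11 beside a ketone. Absolute configuration could come from a catalytic asymmetric synthesis of A1 and not from a resolution that discards half the material.
- Against: no ring is closed. Ring B must still be built from the vinyl and propargyl arms, and the C3 carbonyl and C4 methyl must be introduced beside the quaternary C5. A2 has no C8 methyl and carries a C6 carbonyl, so C8 would need a Δ7-enone, conjugate methyl addition beside C9, and then C6 deoxygenation. Facial control in the vinyl addition rests on distinguishing CH3 from CH2OSi at C9.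
- Comparison: each operation is mechanistically conventional and at least as predictable as the chosen key step. The stereocentres C4 and C8 are, however, spread over later steps, and the sequence should be longer. The chosen plan sets C8 and C9 in the ring-forming event.

**Alternative 2:** Both rings are cut at once (C5–C10 and C3–C4) to the acyclic triene A3, a 1-silyloxydiene tethered through C9 to a tiglyl ketone. Heating would close rings B and A by an intramolecular Diels–Alder reaction to give A4.
- Better than the chosen key step: two rings, two C–C bonds and up to four stereocentres (C3, C4, C5, C10) in one reagent-free step. The tiglyl geometry is transferred stereospecifically into the cis C4/C5 methyl pair, and the diene delivers the C3 oxygen.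
- Against: the trans ring fusion is not assured, since trienones with the activating carbonyl inside the tether often favour the cis-fused mode, and the α-methyl dienophile and quaternary C9 make the balance hard to predict. The only pre-existing stereocentre (acyclic C9) must relay facial selectivity through the tether. A3 needs an enantioselective acyclic quaternary centre and contains a hydrolytically sensitive dienol ether. A4 lacks the C8 methyl and has a C6 carbonyl and a C1=C2 alkene to remove.
- Comparison: superior in complexity generated per step and equal in needing a ring-A carbonyl removed. It is less secure in stereocontrol than the ring-controlled steps of the chosen plan, and comparable or longer overall because of the late C8 methylation.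

**Alternative 3:** The C9–CH3 and C8–CH3 bonds are cut from A6 back to the ring-A enone A5. Forward, a methyl cuprate would add axially to C9 and the regiodefined C7 enolate would be methylated at C8 from the opposite face.
- Equal or better on C8 control: it addresses the trans-diaxial 8α,9β-dimethyl array directly with stereoelectronically favoured axial bond formation, and the enolate regiochemistry is fixed by the conjugate addition. No enol ether geometry is involved.
- Better on protecting groups: C11 is a robust benzyl ether and C3 a ketal (possible because no strong Lewis acid is used), so the C3 reduction/re-oxidation pair is avoided.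
- Against: the cuprate must create a quaternary centre at a β,β-disubstituted position that becomes 1,3-diaxial to the C5 methyl. A γ-alkoxy enone can lose its alkoxide under electron-transfer conditions. Enolate methylation can over-alkylate. No ring is formed, so the decalin A5 must be assembled and made enantiopure first.
- Comparison: equal to the chosen plan in needing C7 deoxygenation beside an epimerisable C8. It is riskier at the conjugate addition than the chosen plan is at the cyclisation, and similar in length.

Key step: step 11

## Route

Step 1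
Reactants: 1 2-bromobut-1-ene; 2 (trimethylsilyl)methylmagnesium chloride
Product: 3 trimethyl(2-methylidenebutyl)silane
Conditions: NiCl2(dppp) (cat.), Et2O, 0 °C to reflux
Reagents that add atoms: none
Why: Kumada cross-coupling of a vinyl bromide with a silylmethyl Grignard reagent is an established route to 2-substituted allylsilanes; no stereocentre is involved and the volatile product is distilled.

Step 2
Reactants: 4 ethyl 2-methyl-4-oxocyclohex-2-ene-1-carboxylate (Hagemann's ester)
Product: 5 ethyl 2,3-dimethyl-4-oxocyclohex-2-ene-1-carboxylate (racemate)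
Conditions: KOtBu, tBuOH, rt; MeI, 0 °C to rt
Reagents that add atoms: iodomethane, SMILES CI
Why: The extended enolate of Hagemann's ester is C-alkylated at the carbon between the carbonyl group and the β-methyl carbon (C4 of the target), a classical enolate alkylation that returns the conjugated enone; the ester-bearing centre stays racemic.

Step 3
Reactants: 5 ethyl 2,3-dimethyl-4-oxocyclohex-2-ene-1-carboxylate; 3 trimethyl(2-methylidenebutyl)silane
Product: 7 ethyl (1R*,2R*,3R*)-2,3-dimethyl-2-(2-methylidenebutyl)-4-oxocyclohexane-1-carboxylate (racemate), via titanium enolate 6 (not isolated)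
Conditions: TiCl4, CH2Cl2, −78 °C; H2O; then NaOEt (cat.), EtOH, 0 °C
Reagents that add atoms: none
Why: Hosomi–Sakurai conjugate allylation: TiCl4 activates the enone and the terminal carbon of the 2-substituted allylsilane attacks C5; A(1,2) strain with the C5 methyl holds the ester pseudoaxial, and axial attack anti to it places the new chain trans to the ester. Axial protonation of the enolate and a brief base equilibration of the ketone α-centre should leave the C4 methyl equatorial, cis to the C5 methyl.

Step 4
Reactants: 7 ethyl (1R*,2R*,3R*)-2,3-dimethyl-2-(2-methylidenebutyl)-4-oxocyclohexane-1-carboxylate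
Product: 8 ethyl (1R*,2R*,3R*,4R*)-4-hydroxy-2,3-dimethyl-2-(2-methylidenebutyl)cyclohexane-1-carboxylate (racemate)
Conditions: SmI2, H2O, Et3N, THF, 0 °C
Reagents that add atoms: none
Why: Ketyl-type single-electron reduction with SmI2 behaves like a dissolving-metal reduction and should give the more stable equatorial (3α) alcohol, trans to the C4 methyl. Hydride reagents are expected to approach away from the axial C5 methyl and give the axial epimer; the ester and the alkene are not reduced.

Step 5
Reactants: 8 ethyl (1R*,2R*,3R*,4R*)-4-hydroxy-2,3-dimethyl-2-(2-methylidenebutyl)cyclohexane-1-carboxylate (racemate)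
Product: 9 ethyl (1R,2R,3R,4R)-4-acetoxy-2,3-dimethyl-2-(2-methylidenebutyl)cyclohexane-1-carboxylate
Conditions: Candida antarctica lipase B (immobilised), vinyl acetate, MTBE, 35 °C, stopped near half conversion; chromatography
Reagents that add atoms: vinyl acetate, SMILES CC(=O)OC=C
Why: Lipase-catalysed kinetic resolution by irreversible transesterification; for a secondary alcohol flanked by a medium (CH2) and a large (CHMe next to a quaternary carbon) group the empirical size rule predicts acylation of the (R)-carbinol, the enantiomer needed. The acetate is separated from the unreacted enantiomeric alcohol.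

Step 6
Reactants: 9 ethyl (1R,2R,3R,4R)-4-acetoxy-2,3-dimethyl-2-(2-methylidenebutyl)cyclohexane-1-carboxylate
Product: 11 1-[(1R,2R,3R,4R)-4-hydroxy-2,3-dimethyl-2-(2-methylidenebutyl)cyclohexyl]ethan-1-one, via silylmethyl ketone 10 (not isolated)
Conditions: Me3SiCH2Li (excess), THF/pentane, −78 to 0 °C; then MeOH, −78 °C; aq. NH4Cl
Reagents that add atoms: (trimethylsilyl)methyllithium, SMILES [Li]C[Si](C)(C)C
Why: Esters react with Me3SiCH2Li to give α-silyl ketones that are shielded from over-addition as their enolates and are protodesilylated by methanol to methyl ketones (acyl substitution followed by protodesilylation). The same reagent cleaves the acetate, so deacetylation and formation of the C9 acetyl group are combined; the cold quench avoids epimerising C10.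

Step 7
Reactants: 11 1-[(1R,2R,3R,4R)-4-hydroxy-2,3-dimethyl-2-(2-methylidenebutyl)cyclohexyl]ethan-1-one
Product: 12 1-[(1R,2R,3R,4R)-4-(tert-butyldimethylsilyloxy)-2,3-dimethyl-2-(2-methylidenebutyl)cyclohexyl]ethan-1-one
Conditions: TBSCl, imidazole, DMF, 40 °C
Reagents that add atoms: tert-butyldimethylsilyl chloride, SMILES CC(C)(C)[Si](C)(C)Cl
Why: Standard silylation of an equatorial secondary alcohol; ketone and alkene are inert, and the silyl ether (unlike a ketal) tolerates the later aluminium Lewis acid.

Step 8
Reactants: 12 1-[(1R,2R,3R,4R)-4-(tert-butyldimethylsilyloxy)-2,3-dimethyl-2-(2-methylidenebutyl)cyclohexyl]ethan-1-one; 13 trimethylsulfonium iodide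
Product: 14 (2S)-2-[(1R,2R,3R,4R)-4-(tert-butyldimethylsilyloxy)-2,3-dimethyl-2-(2-methylidenebutyl)cyclohexyl]-2-methyloxirane
Conditions: 13, n-BuLi, THF, −10 °C; then 12, −10 °C to rt; chromatography
Reagents that add atoms: none
Why: Corey–Chaykovsky methylene transfer: the sulfonium methylide adds irreversibly to the acetyl carbonyl and the betaine closes to the 2-methyl-2-alkyloxirane. In the Felkin–Anh arrangement the quaternary C5 lies anti to the incoming ylide, which passes the C10 hydrogen (the situation of a 20-oxopregnane side chain); this should give the (S)-oxirane, and the minor epimer is removed by chromatography.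

Step 9
Reactants: 14 (2S)-2-[(1R,2R,3R,4R)-4-(tert-butyldimethylsilyloxy)-2,3-dimethyl-2-(2-methylidenebutyl)cyclohexyl]-2-methyloxirane
Product: 16 1-[(1R,2R,3R,6R)-3-(tert-butyldimethylsilyloxy)-1,2-dimethyl-6-[(2S)-2-methyloxiran-2-yl]cyclohexyl]butan-2-one, via ozonide 15 (not isolated)
Conditions: O3, CH2Cl2, −78 °C; then PPh3, −78 °C to rt
Reagents that add atoms: ozone, SMILES [O-][O+]=O
Why: Ozonolysis of the 1,1-disubstituted alkene with reductive work-up unmasks the C7 ethyl ketone only at this point, so the ylide of step 8 never meets two ketones; oxirane and silyl ether are stable to ozone at low temperature.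

Step 10
Reactants: 16 1-[(1R,2R,3R,6R)-3-(tert-butyldimethylsilyloxy)-1,2-dimethyl-6-[(2S)-2-methyloxiran-2-yl]cyclohexyl]butan-2-one
Product: 18 tert-butyl{[(2E)-1-[(1R,2R,3R,6R)-3-(tert-butyldimethylsilyloxy)-1,2-dimethyl-6-[(2S)-2-methyloxiran-2-yl]cyclohexyl]but-2-en-2-yl]oxy}dimethylsilane, via lithium enolate 17 (not isolated)
Conditions: lithium 2,2,6,6-tetramethylpiperidide, LiBr, THF, −78 °C; then TBSCl, DMPU, −78 to 0 °C
Reagents that add atoms: tert-butyldimethylsilyl chloride, SMILES CC(C)(C)[Si](C)(C)Cl
Why: Kinetic deprotonation with a hindered lithium amide removes a proton from the less hindered C8 methylene (not the neopentyl C6) and gives mainly the (E)-enolate, the LiBr mixed aggregate raising that preference. O-silylation after addition of DMPU keeps the geometry, and the oxirane is not attacked at −78 °C.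

Step 11
Reactants: 18 tert-butyl{[(2E)-1-[(1R,2R,3R,6R)-3-(tert-butyldimethylsilyloxy)-1,2-dimethyl-6-[(2S)-2-methyloxiran-2-yl]cyclohexyl]but-2-en-2-yl]oxy}dimethylsilane
Product: 20 3α-(tert-butyldimethylsilyloxy)-9α-(hydroxymethyl)-4β,5β,8α,9β-tetramethyl-trans-decalin-7-one, via aluminium alkoxide 19 (not isolated)
Conditions: MeAlCl2, CH2Cl2, −78 °C; aq. NaHCO3
Reagents that add atoms: none
Why: MeAlCl2 binds the oxirane oxygen and the nucleophilic C8 of the enol ether attacks the fully substituted C9 from the side opposite the breaking C9–O bond; the silyloxocarbenium ion then loses its silyl group as the chloride, leaving the C7 ketone and the C11 aluminium alkoxide. The closest known reaction type is the Lewis-acid epoxide-initiated cationic cyclisation terminated by a silyl enol ether (an intramolecular Mukaiyama-type alkylation). Ring A closes in the 6-exo mode with respect to the oxirane, the enol ether double bond lying inside the new ring, through a chair in which both ring-B side chains are equatorial, which gives the trans-decalin. C9 is controlled by the oxirane configuration through inversion, so its methyl group ends axial (β) and the CH2O group equatorial (α). C8 is controlled by the enol ether geometry: in the chair the substituent cis to C6, which is the methyl group of the (E)-isomer, becomes axial (α), anti to the C9 methyl. The step needs opening at the more substituted oxirane carbon, which the Lewis acid and the ring size secure (attack at C11 would require a seven-membered ring). It also needs C–C bond formation to outrun ionisation or a 1,2-hydride shift, for which the low temperature, the aprotic aluminium Lewis acid and the pre-organised diequatorial chains speak. The equatorial C8 hydrogen of 20 is poorly aligned with the carbonyl π-system, which slows epimerisation during work-up.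

Step 12
Reactants: 20 3α-(tert-butyldimethylsilyloxy)-9α-(hydroxymethyl)-4β,5β,8α,9β-tetramethyl-trans-decalin-7-one
Product: 21 allyl [3α-(tert-butyldimethylsilyloxy)-4β,5β,8α,9β-tetramethyl-7-oxo-trans-decalin-9α-yl]methyl carbonate
Conditions: allyl chloroformate, pyridine, DMAP (cat.), CH2Cl2, 0 °C
Reagents that add atoms: allyl chloroformate, SMILES C=CCOC(=O)Cl
Why: Acylation of the primary alcohol under mild amine-base conditions does not enolise the C7 ketone; the allyl carbonate is chosen because the palladium/formate conditions of step 14 remove it without a separate deprotection.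

Step 13
Reactants: 21 allyl [3α-(tert-butyldimethylsilyloxy)-4β,5β,8α,9β-tetramethyl-7-oxo-trans-decalin-9α-yl]methyl carbonate
Product: 23 9α-[(allyloxycarbonyloxy)methyl]-3α-(tert-butyldimethylsilyloxy)-4β,5β,8α,9β-tetramethyl-trans-Δ6-octalin-7-yl trifluoromethanesulfonate, via potassium enolate 22 (not isolated)
Conditions: KN(SiMe3)2, THF, −78 °C; then PhNTf2, −78 to 0 °C
Reagents that add atoms: N-phenylbis(trifluoromethanesulfonimide), SMILES O=S(=O)(N(c1ccccc1)S(=O)(=O)C(F)(F)F)C(F)(F)F
Why: Kinetic deprotonation takes the axial proton of the C6 methylene and not the equatorial, tertiary C8 hydrogen, so the enolate forms away from C8 and its O-triflation leaves the C8 centre untouched. Reaction at the enolate oxygen avoids nucleophilic attack at the C7 carbon, which is shielded by the axial C5, C9 and C8 methyl groups.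

Step 14
Reactants: 23 9α-[(allyloxycarbonyloxy)methyl]-3α-(tert-butyldimethylsilyloxy)-4β,5β,8α,9β-tetramethyl-trans-Δ6-octalin-7-yl trifluoromethanesulfonate
Product: 24 3α-(tert-butyldimethylsilyloxy)-9α-(hydroxymethyl)-4β,5β,8α,9β-tetramethyl-trans-Δ6-octalin
Conditions: Pd(OAc)2 (cat.), PPh3, HCO2H, Bu3N, DMF, 60 °C
Reagents that add atoms: none
Why: Palladium-catalysed formate reduction of the enol triflate (oxidative addition, formate-to-hydride exchange, reductive elimination) gives the C6=C7 alkene. The same zerovalent palladium/formate system cleaves the allyl carbonate through a π-allyl complex with loss of CO2 and propene, freeing the C11 alcohol.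

Step 15
Reactants: 24 3α-(tert-butyldimethylsilyloxy)-9α-(hydroxymethyl)-4β,5β,8α,9β-tetramethyl-trans-Δ6-octalin
Product: 25 3α-(tert-butyldimethylsilyloxy)-9α-(hydroxymethyl)-4β,5β,8α,9β-tetramethyl-trans-decalin
Conditions: H2 (3 atm), Pd/C, EtOAc, rt
Reagents that add atoms: none
Why: Heterogeneous hydrogenation of the cis-disubstituted C6=C7 alkene creates no stereocentre and completes the removal of the C7 oxygen before the reducible coumarin is introduced.

Step 16
Reactants: 25 3α-(tert-butyldimethylsilyloxy)-9α-(hydroxymethyl)-4β,5β,8α,9β-tetramethyl-trans-decalin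
Product: 26 [3α-(tert-butyldimethylsilyloxy)-4β,5β,8α,9β-tetramethyl-trans-decalin-9α-yl]methyl trifluoromethanesulfonate
Conditions: Tf2O, 2,6-lutidine, CH2Cl2, −78 to −40 °C; cold work-up, used at once
Reagents that add atoms: trifluoromethanesulfonic anhydride, SMILES O=S(=O)(OS(=O)(=O)C(F)(F)F)C(F)(F)F
Why: O-sulfonylation of the neopentyl alcohol provides the one leaving group reactive enough for substitution at C11; C9 carries no hydrogen, so elimination is impossible.

Step 17
Reactants: 26 [3α-(tert-butyldimethylsilyloxy)-4β,5β,8α,9β-tetramethyl-trans-decalin-9α-yl]methyl trifluoromethanesulfonate; 27 umbelliferone (7-hydroxycoumarin)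
Product: 28 7-{[3α-(tert-butyldimethylsilyloxy)-4β,5β,8α,9β-tetramethyl-trans-decalin-9α-yl]methoxy}coumarin
Conditions: Cs2CO3, DMF, 0 °C to rt
Reagents that add atoms: none
Why: Williamson-type SN2 O-alkylation of caesium umbelliferonate by the primary triflate in a dipolar aprotic solvent; the weakly basic phenoxide leaves the lactone and the silyl ether intact.

Step 18
Reactants: 28 7-{[3α-(tert-butyldimethylsilyloxy)-4β,5β,8α,9β-tetramethyl-trans-decalin-9α-yl]methoxy}coumarin
Product: 29 7-{[3α-hydroxy-4β,5β,8α,9β-tetramethyl-trans-decalin-9α-yl]methoxy}coumarin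
Conditions: HF (48% aq.), MeCN, rt
Reagents that add atoms: none
Why: Fluoride-mediated cleavage of the secondary silyl ether under acidic conditions, to which the aryl alkyl ether and the coumarin lactone are stable.

Step 19
Reactants: 29 7-{[3α-hydroxy-4β,5β,8α,9β-tetramethyl-trans-decalin-9α-yl]methoxy}coumarin
Product: 30 7-{[4β,5β,8α,9β-tetramethyl-3-oxo-trans-decalin-9α-yl]methoxy}coumarin (CNP0241391.2)
Conditions: Dess–Martin periodinane, CH2Cl2, rt
Reagents that add atoms: none
Why: Dess–Martin oxidation of the secondary alcohol to the C3 ketone under neutral conditions; the adjacent C4 methyl is already in its stable equatorial configuration, so the target configuration is retained.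

## Compound list

1 | 2-bromobut-1-ene | CCC(Br)=C | starting material
2 | (trimethylsilyl)methylmagnesium chloride | C[Si](C)(C)C[Mg]Cl | starting material
3 | trimethyl(2-methylidenebutyl)silane | CCC(=C)C[Si](C)(C)C | intermediate
4 | ethyl 2-methyl-4-oxocyclohex-2-ene-1-carboxylate (Hagemann's ester, racemate) | CCOC(=O)C1CCC(=O)C=C1C | starting material
5 | ethyl 2,3-dimethyl-4-oxocyclohex-2-ene-1-carboxylate (racemate) | CCOC(=O)C1CCC(=O)C(C)=C1C | intermediate
6 | trichlorotitanium enolate of 7 (racemate; not isolated) | CCC(=C)C[C@@]1(C)[C@@H](CCC(O[Ti](Cl)(Cl)Cl)=C1C)C(=O)OCC | intermediate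
7 | ethyl (1R*,2R*,3R*)-2,3-dimethyl-2-(2-methylidenebutyl)-4-oxocyclohexane-1-carboxylate (racemate; side chain trans to ester, C3 methyl cis to C2 methyl) | CCC(=C)C[C@@]1(C)[C@@H](CCC(=O)[C@@H]1C)C(=O)OCC | intermediate
8 | ethyl (1R*,2R*,3R*,4R*)-4-hydroxy-2,3-dimethyl-2-(2-methylidenebutyl)cyclohexane-1-carboxylate (racemate; equatorial OH trans to C3 methyl) | CCC(=C)C[C@@]1(C)[C@@H](CC[C@@H](O)[C@@H]1C)C(=O)OCC | intermediate
9 | ethyl (1R,2R,3R,4R)-4-acetoxy-2,3-dimethyl-2-(2-methylidenebutyl)cyclohexane-1-carboxylate | CCC(=C)C[C@@]1(C)[C@@H](CC[C@@H](OC(C)=O)[C@@H]1C)C(=O)OCC | intermediate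
10 | 1-[(1R,2R,3R,4R)-4-hydroxy-2,3-dimethyl-2-(2-methylidenebutyl)cyclohexyl]-2-(trimethylsilyl)ethan-1-one (present as its lithium salts; not isolated) | CCC(=C)C[C@@]1(C)[C@@H](CC[C@@H](O)[C@@H]1C)C(=O)C[Si](C)(C)C | intermediate
11 | 1-[(1R,2R,3R,4R)-4-hydroxy-2,3-dimethyl-2-(2-methylidenebutyl)cyclohexyl]ethan-1-one | CCC(=C)C[C@@]1(C)[C@@H](CC[C@@H](O)[C@@H]1C)C(C)=O | intermediate
12 | 1-[(1R,2R,3R,4R)-4-(tert-butyldimethylsilyloxy)-2,3-dimethyl-2-(2-methylidenebutyl)cyclohexyl]ethan-1-one | CCC(=C)C[C@@]1(C)[C@@H](CC[C@@H](O[Si](C)(C)C(C)(C)C)[C@@H]1C)C(C)=O | intermediate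
13 | trimethylsulfonium iodide | C[S+](C)C.[I-] | starting material
14 | (2S)-2-[(1R,2R,3R,4R)-4-(tert-butyldimethylsilyloxy)-2,3-dimethyl-2-(2-methylidenebutyl)cyclohexyl]-2-methyloxirane | CCC(=C)C[C@@]1(C)[C@@H](CC[C@@H](O[Si](C)(C)C(C)(C)C)[C@@H]1C)[C@@]2(C)CO2 | intermediate
15 | secondary ozonide (1,2,4-trioxolane) of 14 (not isolated) | CCC1(C[C@@]2(C)[C@@H](CC[C@@H](O[Si](C)(C)C(C)(C)C)[C@@H]2C)[C@@]3(C)CO3)OCOO1 | intermediate
16 | 1-[(1R,2R,3R,6R)-3-(tert-butyldimethylsilyloxy)-1,2-dimethyl-6-[(2S)-2-methyloxiran-2-yl]cyclohexyl]butan-2-one | CCC(=O)C[C@@]1(C)[C@@H](CC[C@@H](O[Si](C)(C)C(C)(C)C)[C@@H]1C)[C@@]2(C)CO2 | intermediate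
17 | lithium (E)-enolate of 16 at C7/C8 (not isolated) | C/C=C(/O[Li])C[C@@]1(C)[C@@H](CC[C@@H](O[Si](C)(C)C(C)(C)C)[C@@H]1C)[C@@]2(C)CO2 | intermediate
18 | tert-butyl{[(2E)-1-[(1R,2R,3R,6R)-3-(tert-butyldimethylsilyloxy)-1,2-dimethyl-6-[(2S)-2-methyloxiran-2-yl]cyclohexyl]but-2-en-2-yl]oxy}dimethylsilane (ring-B (E)-silyl enol ether with the C9 methyloxirane) | C/C=C(/O[Si](C)(C)C(C)(C)C)C[C@@]1(C)[C@@H](CC[C@@H](O[Si](C)(C)C(C)(C)C)[C@@H]1C)[C@@]2(C)CO2 | intermediate
19 | chloro(methyl)aluminium C11-alkoxide of 20 (not isolated) | C[C@@H]1C(=O)C[C@@]2(C)[C@@H](CC[C@@H](O[Si](C)(C)C(C)(C)C)[C@@H]2C)[C@]1(C)CO[Al](C)Cl | intermediate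
20 | 3α-(tert-butyldimethylsilyloxy)-9α-(hydroxymethyl)-4β,5β,8α,9β-tetramethyl-trans-decalin-7-one (10α-H) | C[C@@H]1C(=O)C[C@@]2(C)[C@@H](CC[C@@H](O[Si](C)(C)C(C)(C)C)[C@@H]2C)[C@]1(C)CO | intermediate
21 | allyl [3α-(tert-butyldimethylsilyloxy)-4β,5β,8α,9β-tetramethyl-7-oxo-trans-decalin-9α-yl]methyl carbonate | C[C@@H]1C(=O)C[C@@]2(C)[C@@H](CC[C@@H](O[Si](C)(C)C(C)(C)C)[C@@H]2C)[C@]1(C)COC(=O)OCC=C | intermediate
22 | potassium C6=C7 enolate of 21 (not isolated) | C[C@@H]1C(O[K])=C[C@@]2(C)[C@@H](CC[C@@H](O[Si](C)(C)C(C)(C)C)[C@@H]2C)[C@]1(C)COC(=O)OCC=C | intermediate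
23 | 9α-[(allyloxycarbonyloxy)methyl]-3α-(tert-butyldimethylsilyloxy)-4β,5β,8α,9β-tetramethyl-trans-Δ6-octalin-7-yl trifluoromethanesulfonate | C[C@@H]1C(OS(=O)(=O)C(F)(F)F)=C[C@@]2(C)[C@@H](CC[C@@H](O[Si](C)(C)C(C)(C)C)[C@@H]2C)[C@]1(C)COC(=O)OCC=C | intermediate
24 | 3α-(tert-butyldimethylsilyloxy)-9α-(hydroxymethyl)-4β,5β,8α,9β-tetramethyl-trans-Δ6-octalin | C[C@@H]1C=C[C@@]2(C)[C@@H](CC[C@@H](O[Si](C)(C)C(C)(C)C)[C@@H]2C)[C@]1(C)CO | intermediate
25 | 3α-(tert-butyldimethylsilyloxy)-9α-(hydroxymethyl)-4β,5β,8α,9β-tetramethyl-trans-decalin | C[C@@H]1CC[C@@]2(C)[C@@H](CC[C@@H](O[Si](C)(C)C(C)(C)C)[C@@H]2C)[C@]1(C)CO | intermediate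
26 | [3α-(tert-butyldimethylsilyloxy)-4β,5β,8α,9β-tetramethyl-trans-decalin-9α-yl]methyl trifluoromethanesulfonate | C[C@@H]1CC[C@@]2(C)[C@@H](CC[C@@H](O[Si](C)(C)C(C)(C)C)[C@@H]2C)[C@]1(C)COS(=O)(=O)C(F)(F)F | intermediate
27 | umbelliferone (7-hydroxycoumarin) | Oc1ccc2ccc(=O)oc2c1 | starting material
28 | 7-{[3α-(tert-butyldimethylsilyloxy)-4β,5β,8α,9β-tetramethyl-trans-decalin-9α-yl]methoxy}coumarin | C[C@@H]1CC[C@@]2(C)[C@@H](CC[C@@H](O[Si](C)(C)C(C)(C)C)[C@@H]2C)[C@]1(C)COc1ccc2ccc(=O)oc2c1 | intermediate
29 | 7-{[3α-hydroxy-4β,5β,8α,9β-tetramethyl-trans-decalin-9α-yl]methoxy}coumarin | C[C@@H]1CC[C@@]2(C)[C@@H](CC[C@@H](O)[C@@H]2C)[C@]1(C)COc1ccc2ccc(=O)oc2c1 | intermediate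
30 | 7-{[4β,5β,8α,9β-tetramethyl-3-oxo-trans-decalin-9α-yl]methoxy}coumarin (CNP0241391.2) | C[C@@H]1CC[C@@]2(C)[C@@H](CCC(=O)[C@@H]2C)[C@]1(C)COc1ccc2ccc(=O)oc2c1 | target

## Step count and least certain steps

Total: 19 steps. Longest linear sequence: 18 steps (steps 2–19, from Hagemann's ester 4); step 1 prepares the allylsilane 3 on the side.

**Step 11 (key step).** Most likely failures are processes that compete with ring closure once the aluminium Lewis acid has activated the 2,2-disubstituted oxirane: a 1,2-hydride shift to the aldehyde, capture by chloride, or ionisation to a free tertiary cation before the C8–C9 bond forms, which would erode the C9 configuration. Hydrolytic loss of the enol ether would stop the reaction, and any (Z)-enol ether carried in from step 10 would appear as the C8 epimer. Fallback (from 16, back at 20): replace the oxygen-based terminator by a carbon-based one.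
- The (E)-lithium enolate of 16, made as in step 10, is trapped with PhNTf2 to give the (E)-enol triflate F1.
- Kumada coupling of F1 with 2 and Pd(PPh3)4 gives, with retention of geometry, the (E)-allylsilane F2.
- Lewis-acid closure of F2 (TiCl4, CH2Cl2, −78 °C), an allylsilane-terminated epoxide cyclisation with the same chair and the same inversion at C9, gives the 7-methylidene alcohol F3.
- Ozonolysis of F3 (O3; PPh3) returns 20.

**Step 4.** The risk is incomplete thermodynamic control in the protonation of the ketyl/organosamarium intermediate, giving the axial alcohol that the lipase would not accept. Fallback (from 7, back at 8): run a true dissolving-metal reduction on a substrate without an ester.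
- Saponification (LiOH, aq. THF) gives the keto acid F4.
- Li/NH3 reduces only the ketone of the carboxylate, to the equatorial hydroxy acid F5.
- Re-esterification (EtI, K2CO3, DMF) gives 8.

**Step 5.** The risk is slow acyl transfer or poor enantiomer discrimination, because the carbinol is flanked by a CHMe group next to a quaternary carbon. Fallback (from 8, back at 11): covalent resolution.
- Esterification of racemic 8 with (S)-O-methylmandelic acid (DCC, DMAP) and separation of the diastereomeric esters by chromatography or crystallisation gives the (S)-O-methylmandelate F6 of the (1R,2R,3R,4R)-alcohol.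
- F6 is treated with Me3SiCH2Li and then MeOH exactly as in step 6, which cleaves the auxiliary ester and converts the ethyl ester, giving 11.

**Step 8.** The risk is facial selection that is opposite to or weaker than predicted (the ylide is small and its transition state early), or enolisation of the hindered methyl ketone by the basic ylide in place of addition. Fallback (from 12, back at 14): exchange the roles of the two C9 substituents.
- The kinetic enolate of 12 (LiN(iPr)2, THF, −78 °C) is chlorinated with N-chlorosuccinimide to the chloromethyl ketone F7.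
- MeMgBr then adds. The nucleophile is now the methyl group, so the face that gave the wrong oxirane with the ylide gives the right chlorohydrin F8.
- K2CO3 in MeOH closes F8 to 14.

**Step 17.** The risk is slow substitution at the neopentyl C11, which would let ionisation of the triflate with a 1,2-alkyl shift (ring expansion or methyl migration) compete. Fallback (from 25, back at 28): make the aryl–oxygen bond instead of the alkyl–oxygen bond. Palladium-catalysed C–O coupling of alcohol 25 with commercial 7-bromocoumarin (Pd2(dba)3, tBuBrettPhos, Cs2CO3, toluene, 80 °C) gives 28 directly. No substitution at C11 is involved and no new intermediate is made (F0).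

## Further compounds

F1 | step 11 | (2E)-1-[(1R,2R,3R,6R)-3-(tert-butyldimethylsilyloxy)-1,2-dimethyl-6-[(2S)-2-methyloxiran-2-yl]cyclohexyl]but-2-en-2-yl trifluoromethanesulfonate | C/C=C(/OS(=O)(=O)C(F)(F)F)C[C@@]1(C)[C@@H](CC[C@@H](O[Si](C)(C)C(C)(C)C)[C@@H]1C)[C@@]2(C)CO2
F2 | step 11 | (E)-allylsilane: {2-[[(1R,2R,3R,6R)-3-(tert-butyldimethylsilyloxy)-1,2-dimethyl-6-[(2S)-2-methyloxiran-2-yl]cyclohexyl]methyl]but-2-en-1-yl}trimethylsilane | C/C=C(/C[Si](C)(C)C)C[C@@]1(C)[C@@H](CC[C@@H](O[Si](C)(C)C(C)(C)C)[C@@H]1C)[C@@]2(C)CO2
F3 | step 11 | 3α-(tert-butyldimethylsilyloxy)-9α-(hydroxymethyl)-4β,5β,8α,9β-tetramethyl-7-methylidene-trans-decalin | C[C@@H]1C(=C)C[C@@]2(C)[C@@H](CC[C@@H](O[Si](C)(C)C(C)(C)C)[C@@H]2C)[C@]1(C)CO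
F4 | step 4 | (1R*,2R*,3R*)-2,3-dimethyl-2-(2-methylidenebutyl)-4-oxocyclohexane-1-carboxylic acid (racemate) | CCC(=C)C[C@@]1(C)[C@@H](CCC(=O)[C@@H]1C)C(=O)O
F5 | step 4 | (1R*,2R*,3R*,4R*)-4-hydroxy-2,3-dimethyl-2-(2-methylidenebutyl)cyclohexane-1-carboxylic acid (racemate) | CCC(=C)C[C@@]1(C)[C@@H](CC[C@@H](O)[C@@H]1C)C(=O)O
F6 | step 5 | ethyl (1R,2R,3R,4R)-4-{[(2S)-2-methoxy-2-phenylacetyl]oxy}-2,3-dimethyl-2-(2-methylidenebutyl)cyclohexane-1-carboxylate | CCC(=C)C[C@@]1(C)[C@@H](CC[C@@H](OC(=O)[C@@H](OC)c2ccccc2)[C@@H]1C)C(=O)OCC
F7 | step 8 | 2-chloro-1-[(1R,2R,3R,4R)-4-(tert-butyldimethylsilyloxy)-2,3-dimethyl-2-(2-methylidenebutyl)cyclohexyl]ethan-1-one | CCC(=C)C[C@@]1(C)[C@@H](CC[C@@H](O[Si](C)(C)C(C)(C)C)[C@@H]1C)C(=O)CCl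
F8 | step 8 | (2S)-1-chloro-2-[(1R,2R,3R,4R)-4-(tert-butyldimethylsilyloxy)-2,3-dimethyl-2-(2-methylidenebutyl)cyclohexyl]propan-2-ol | CCC(=C)C[C@@]1(C)[C@@H](CC[C@@H](O[Si](C)(C)C(C)(C)C)[C@@H]1C)[C@@](O)(C)CCl
F0 | step 17 | none | none
A1 | alternative 1 | 4-[(tert-butyldiphenylsilyloxy)methyl]-2,4-dimethylcyclohex-2-en-1-one (ring-A enone with the C9 quaternary centre) | CC1=C[C@](C)(CO[Si](c2ccccc2)(c2ccccc2)C(C)(C)C)CCC1=O
A2 | alternative 1 | 4-[(tert-butyldiphenylsilyloxy)methyl]-2,4-dimethyl-2-(3-trimethylsilylprop-2-ynyl)-3-vinylcyclohexan-1-one (C5, C10, C9 as in the target) | C[Si](C)(C)C#CC[C@@]1(C)C(=O)CC[C@@](C)(CO[Si](c2ccccc2)(c2ccccc2)C(C)(C)C)[C@@H]1C=C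
A3 | alternative 2 | acyclic triene: (E,E)-1-(tert-butyldimethylsilyloxy)diene tethered through the C9 quaternary centre to an (E)-2-methylbut-2-enoyl (tiglyl) ketone | C/C=C(\C)C(=O)CC[C@@](C)(CO[Si](c1ccccc1)(c1ccccc1)C(C)(C)C)/C=C/C=C/O[Si](C)(C)C(C)(C)C
A4 | alternative 2 | trans-fused Δ1-octalin-6-one with 3β-(tert-butyldimethylsilyloxy), 4β,5β,9β-trimethyl and 9α-(tert-butyldiphenylsilyloxymethyl) groups | O=C1CC[C@@](C)(CO[Si](c3ccccc3)(c3ccccc3)C(C)(C)C)[C@@H]2C=C[C@H](O[Si](C)(C)C(C)(C)C)[C@H](C)[C@@]12C
A5 | alternative 3 | 9-(benzyloxymethyl)-4β,5β-dimethyl-trans-Δ8-octalin-7-one 3-(ethylene ketal) | O=C1C[C@@]2(C)[C@@H](CCC3(OCCO3)[C@@H]2C)C(COCc4ccccc4)=C1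
A6 | alternative 3 | 9α-(benzyloxymethyl)-4β,5β,8α,9β-tetramethyl-trans-decalin-7-one 3-(ethylene ketal) | C[C@@H]1C(=O)C[C@@]2(C)[C@@H](CCC3(OCCO3)[C@@H]2C)[C@]1(C)COCc1ccccc1
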